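**Plan**
- **Cuts:** once the two phenol protecting groups are off, ring A is cut at C5–C6, C7–C8 and C4a–C8a (flavanone numbering). This dissolves it into three alkynes: C4a≡C5, C6≡C7 and C8≡C8a.
- **Enabling feature:** C4a and C8a are already bridged by C4(=O), C3, C2 and O1. Two of the alkynes therefore belong to one 1,7-diyne (terminal ynone plus prenylated alkynyl ether), and ring C is its tether ring. The C4 carbonyl and the oxygens on C7 and C8a make donor and acceptor carbons alternate round ring A.
- **Further cuts:** C8–prenyl (alkylation of a lithium alkynyl ether), O1–C8a (trichloroethylene), C3–C4 (aldol) and C6–prenyl (allylic substitution).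
- **Forward order:** ring B is bought. Fragment 1 (siloxyalkyne 6, two steps) and fragment 2 (diyne 21, eight steps) are made separately. Rings A and C then arise together in one rhodium-catalysed (2+2+2) cycloaddition, and two deprotections finish the synthesis.
- **Stereochemistry:** C2 (S), the only stereocentre, is set by a CBS reduction of aryl ketone 12 and is a spectator afterwards. The ketone that makes the diyne fragile is unveiled only in the step before the cycloaddition.

Key step: step 11

Assumption: 11 and 12 are racemic, and 13 and 15–20 are mixtures of epimers at the carbinol carbon that becomes C4. Step 10 erases this centre, so the epimers are carried on together. From 19 onwards everything is handled at or below room temperature and kept away from acid.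

Step 1
Reactants: 1 prenyl bromide (1-bromo-3-methylbut-2-ene); 2 ethynylmagnesium bromide
Product: 3 5-methylhex-4-en-1-yne
Conditions: CuCl (5 mol %), 2 in excess, THF, 0 °C → rt; fractional distillation
Reagents that add atoms: none
Why: Copper-catalysed SN2 coupling of an alkynyl Grignard reagent with a primary allylic bromide is the classical 1,4-enyne synthesis; attack at the unhindered CH2 end keeps the trisubstituted alkene, and excess 2 limits double alkylation.

Step 2
Reactants: 3 5-methylhex-4-en-1-yne
Product: 6 triisopropyl[(5-methylhex-4-en-1-yn-1-yl)oxy]silane, via lithium acetylide 4 (not isolated), via lithium ynolate 5 (not isolated)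
Conditions: n-BuLi, THF, −78 °C; t-BuOOLi (from t-BuOOH + LiN(SiMe3)2, THF, −78 °C), −78 → 0 °C; TIPSOTf, −78 → 0 °C
Reagents that add atoms: tert-butyl hydroperoxide, CC(C)(C)OO; triisopropylsilyl triflate, CC(C)[Si](OS(=O)(=O)C(F)(F)F)(C(C)C)C(C)C
Why: Oxidation of a lithium acetylide with lithium tert-butyl peroxide (displacement of tert-butoxide at oxygen) gives the ynolate, which the bulky silyl triflate traps on oxygen rather than carbon; this is the standard entry to storable triisopropylsilyl ynol ethers.

Step 3
Reactants: 7 4'-hydroxyacetophenone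
Product: 8 1-[4-(methoxymethoxy)phenyl]ethan-1-one
Conditions: MOMCl, i-Pr2NEt, CH2Cl2, 0 °C → rt
Reagents that add atoms: chloromethyl methyl ether, COCCl
Why: Williamson-type O-alkylation of an acidic phenol; the acetal survives the amide bases, KH, n-BuLi, borane and fluoride used later and falls in dilute acid.

Step 4
Reactants: 8 1-[4-(methoxymethoxy)phenyl]ethan-1-one; 9 3-(trimethylsilyl)prop-2-ynal
Product: 11 (±)-3-hydroxy-1-[4-(methoxymethoxy)phenyl]-5-(trimethylsilyl)pent-4-yn-1-one, via lithium enolate 10 (not isolated)
Conditions: LiN(i-Pr)2, THF, −78 °C; 9, −78 °C; AcOH/THF quench at −78 °C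
Reagents that add atoms: none
Why: Aldol addition of a kinetic lithium enolate to a non-enolisable, highly electrophilic ynal forms the C3–C4 bond by 1,2-addition, and the cold acidic quench prevents retro-aldol and dehydration; the carbinol centre is deliberately left racemic.

Step 5
Reactants: 11 (±)-3-hydroxy-1-[4-(methoxymethoxy)phenyl]-5-(trimethylsilyl)pent-4-yn-1-one
Product: 12 (±)-1-[4-(methoxymethoxy)phenyl]-3-[(triisopropylsilyl)oxy]-5-(trimethylsilyl)pent-4-yn-1-one
Conditions: TIPSOTf (1.1 equiv), 2,6-lutidine, CH2Cl2, −78 → 0 °C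
Reagents that add atoms: triisopropylsilyl triflate, CC(C)[Si](OS(=O)(=O)C(F)(F)F)(C(C)C)C(C)C
Why: Silyl triflate/lutidine O-silylation of a secondary alcohol outruns enol silylation and acetal cleavage in the cold, and triisopropylsilyl is chosen as the common silyl group least prone to O-to-O migration under the alkoxide conditions of step 7.

Step 6
Reactants: 12 (±)-1-[4-(methoxymethoxy)phenyl]-3-[(triisopropylsilyl)oxy]-5-(trimethylsilyl)pent-4-yn-1-one
Product: 13 (1S,3RS)-1-[4-(methoxymethoxy)phenyl]-3-[(triisopropylsilyl)oxy]-5-(trimethylsilyl)pent-4-yn-1-ol (mixture of C3 epimers)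
Conditions: (R)-2-methyl-CBS-oxazaborolidine (15 mol %), BH3·SMe2, THF, −20 °C; MeOH quench
Reagents that add atoms: none
Why: Corey–Bakshi–Shibata reduction: the (R)-oxazaborolidine–borane complex binds the ketone with the aryl group as the large substituent and delivers hydride to the Re face, setting the future C2 as S under catalyst control, with the remote silyloxy-bearing centre expected to have little influence.

Step 7
Reactants: 13 (1S,3RS)-1-[4-(methoxymethoxy)phenyl]-3-[(triisopropylsilyl)oxy]-5-(trimethylsilyl)pent-4-yn-1-ol; 14 trichloroethylene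
Product: 16 {(3RS,5S)-5-{[(E)-1,2-dichloroethenyl]oxy}-5-[4-(methoxymethoxy)phenyl]-3-[(triisopropylsilyl)oxy]pent-1-yn-1-yl}trimethylsilane, via potassium alkoxide 15 (not isolated)
Conditions: KH, THF, 0 °C → rt; 14, −50 °C → rt
Reagents that add atoms: none
Why: First stage of the trichloroethylene route to alkynyl ethers: base-induced loss of HCl gives dichloroacetylene, to which the alkoxide adds anti to give the E-dichlorovinyl ether; secondary benzylic alcohols are proven substrates, and the C–O bond at the stereocentre is not touched.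

Step 8
Reactants: 16 the (E)-1,2-dichlorovinyl ether; 1 prenyl bromide
Product: 19 {(3RS,5S)-5-[4-(methoxymethoxy)phenyl]-5-[(5-methylhex-4-en-1-yn-1-yl)oxy]-3-[(triisopropylsilyl)oxy]pent-1-yn-1-yl}trimethylsilane, via chloroalkynyl ether 17 (not isolated), via lithium alkynyl ether 18 (not isolated)
Conditions: n-BuLi (2.2 equiv), THF, −78 → −40 °C; 1, HMPA, −78 °C → rt
Reagents that add atoms: none
Why: Second stage of the same route: deprotonation with loss of LiCl, then chlorine–lithium exchange, gives the lithium alkoxyacetylide, whose SN2 alkylation with reactive primary halides in THF/HMPA is established; the C-silyl group keeps the other alkyne from being metalated.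

Step 9
Reactants: 19 the bis-silylated diyne
Product: 20 (3RS,5S)-5-[4-(methoxymethoxy)phenyl]-5-[(5-methylhex-4-en-1-yn-1-yl)oxy]pent-1-yn-3-ol (mixture of C3 epimers)
Conditions: Bu4NF (2.5 equiv), THF, 0 °C → rt; chromatography on Et3N-deactivated silica
Reagents that add atoms: none
Why: Fluoride desilylation cleaves the C(sp)–SiMe3 and the O–Si(i-Pr)3 bonds in one operation while the alkynyl ether, acetal and alkenes are inert to fluoride; deactivated silica avoids acid-catalysed addition to the alkynyl ether.

Step 10
Reactants: 20 (3RS,5S)-5-[4-(methoxymethoxy)phenyl]-5-[(5-methylhex-4-en-1-yn-1-yl)oxy]pent-1-yn-3-ol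
Product: 21 (5S)-5-[4-(methoxymethoxy)phenyl]-5-[(5-methylhex-4-en-1-yn-1-yl)oxy]pent-1-yn-3-one
Conditions: activated MnO2 (excess), CH2Cl2, rt; filtration through Celite, filtrate used at once without heating
Reagents that add atoms: none
Why: Heterogeneous MnO2 oxidation of a propargylic alcohol is neutral, so neither acid (hydration of the alkynyl ether) nor amine base (E1cB loss of the alkynyloxy group) meets the product; both epimers converge on one ynone in the solvent of the next step.

Step 11
Reactants: 21 (5S)-5-[4-(methoxymethoxy)phenyl]-5-[(5-methylhex-4-en-1-yn-1-yl)oxy]pent-1-yn-3-one; 6 triisopropyl[(5-methylhex-4-en-1-yn-1-yl)oxy]silane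
Product: 22 (2S)-2-[4-(methoxymethoxy)phenyl]-6,8-bis(3-methylbut-2-en-1-yl)-7-[(triisopropylsilyl)oxy]chroman-4-one
Conditions: [Rh(cod)2]BF4 (10 mol %), rac-BINAP (10 mol %), pre-activated under H2 (1 atm) in CH2Cl2, then H2 replaced by argon; 6 (3 equiv), slow addition of 21, CH2Cl2, rt
Reagents that add atoms: none
Why: Proposed new method: the cationic monovalent-rhodium bisphosphine complex should bind the electron-poor terminal ynone of 21 and the electron-rich siloxyalkyne 6, couple them oxidatively head to tail (C5–C6) to a rhodacyclopentadiene, insert the tethered alkynyl ether (C7–C8) and release the arene by reductive elimination (C4a–C8a), and the alternative start by oxidative coupling within the diyne followed by insertion of 6 ends at the same product. The closest known reaction type is the room-temperature (2+2+2) cycloaddition of tethered diynes with monoalkynes under cationic rhodium/BINAP catalysis, known for alkynyl ethers and for alkynyl ketones, whereas a siloxyalkyne partner and an alkyl alkynyl ether/ynone 1,7-diyne have not been shown. Ring A closes as a six-membered carbocycle by metal-templated union of the three C≡C units, and ring C closes in the same event as a six-membered oxacycle by annulation, since the four-atom tether C4–C3–C2–O1 already spans C4a and C8a. No stereocentre is formed, and C2 sits on the tether with none of its bonds involved, so its S configuration should pass unchanged under neutral conditions at room temperature (the racemic ligand suffices). The step needs cross- rather than self-cyclotrimerisation and the orientation of 6 that places its prenyl-bearing carbon at C6 next to C5–H: donor and acceptor carbons alternate round the nascent ring (C5, C7 and C8a electrophilic, C4a, C6 and C8 nucleophilic), so all three new bonds are polarity-matched only in this orientation, and an excess of 6 with slow addition of 21 disfavours self-reaction. The steric price of seating the silyloxy group between two prenyl groups opposes this electronic bias, which is why the regiochemical outcome remains the open point.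

Step 12
Reactants: 22 (2S)-2-[4-(methoxymethoxy)phenyl]-6,8-bis(3-methylbut-2-en-1-yl)-7-[(triisopropylsilyl)oxy]chroman-4-one
Product: 23 (2S)-2-(4-hydroxyphenyl)-6,8-bis(3-methylbut-2-en-1-yl)-7-[(triisopropylsilyl)oxy]chroman-4-one
Conditions: HCl (ca. 0.5 M), MeOH, rt → 40 °C
Reagents that add atoms: none
Why: Acid-catalysed acetal exchange of an aryl methoxymethyl ether with methanol, a standard operation on prenylated flavonoids; it is run while O7 still carries the acid-stable hindered silyl group, so neither prenyl group has a free ortho phenol for chroman formation.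

Step 13
Reactants: 23 (2S)-2-(4-hydroxyphenyl)-6,8-bis(3-methylbut-2-en-1-yl)-7-[(triisopropylsilyl)oxy]chroman-4-one
Product: 24 (2S)-7-hydroxy-2-(4-hydroxyphenyl)-6,8-bis(3-methylbut-2-en-1-yl)chroman-4-one (CNP0283993.2)
Conditions: Bu4NF/AcOH (1:1), THF, 0 °C
Reagents that add atoms: none
Why: Fluoride cleavage of an aryl silyl ether, buffered with acetic acid so the medium never turns basic, which avoids retro-oxa-Michael opening to the chalcone and the racemisation of C2 that would follow.

**Compound list**
1 | prenyl bromide (1-bromo-3-methylbut-2-ene) | CC(C)=CCBr | starting material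
2 | ethynylmagnesium bromide | C#C[Mg]Br | starting material
3 | 5-methylhex-4-en-1-yne | C#CCC=C(C)C | intermediate
4 | lithium 5-methylhex-4-en-1-yn-1-ide | [Li]C#CCC=C(C)C | intermediate
5 | lithium 5-methylhex-4-en-1-yn-1-olate | [Li+].[O-]C#CCC=C(C)C | intermediate
6 | triisopropyl[(5-methylhex-4-en-1-yn-1-yl)oxy]silane | CC(C)=CCC#CO[Si](C(C)C)(C(C)C)C(C)C | intermediate
7 | 4'-hydroxyacetophenone | CC(=O)c1ccc(O)cc1 | starting material
8 | 1-[4-(methoxymethoxy)phenyl]ethan-1-one | CC(=O)c1ccc(OCOC)cc1 | intermediate
9 | 3-(trimethylsilyl)prop-2-ynal | C[Si](C)(C)C#CC=O | starting material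
10 | lithium enolate of 8 | [Li+].[O-]C(=C)c1ccc(OCOC)cc1 | intermediate
11 | (±)-3-hydroxy-1-[4-(methoxymethoxy)phenyl]-5-(trimethylsilyl)pent-4-yn-1-one | C[Si](C)(C)C#CC(O)CC(=O)c1ccc(OCOC)cc1 | intermediate
12 | (±)-1-[4-(methoxymethoxy)phenyl]-3-[(triisopropylsilyl)oxy]-5-(trimethylsilyl)pent-4-yn-1-one | C[Si](C)(C)C#CC(O[Si](C(C)C)(C(C)C)C(C)C)CC(=O)c1ccc(OCOC)cc1 | intermediate
13 | (1S,3RS)-1-[4-(methoxymethoxy)phenyl]-3-[(triisopropylsilyl)oxy]-5-(trimethylsilyl)pent-4-yn-1-ol | C[Si](C)(C)C#CC(O[Si](C(C)C)(C(C)C)C(C)C)C[C@H](O)c1ccc(OCOC)cc1 | intermediate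
14 | trichloroethylene | ClC=C(Cl)Cl | starting material
15 | potassium alkoxide of 13 | C[Si](C)(C)C#CC(O[Si](C(C)C)(C(C)C)C(C)C)C[C@H]([O-])c1ccc(OCOC)cc1.[K+] | intermediate
16 | {(3RS,5S)-5-{[(E)-1,2-dichloroethenyl]oxy}-5-[4-(methoxymethoxy)phenyl]-3-[(triisopropylsilyl)oxy]pent-1-yn-1-yl}trimethylsilane | C[Si](C)(C)C#CC(O[Si](C(C)C)(C(C)C)C(C)C)C[C@H](O/C(Cl)=C\Cl)c1ccc(OCOC)cc1 | intermediate
17 | {(3RS,5S)-5-[(chloroethynyl)oxy]-5-[4-(methoxymethoxy)phenyl]-3-[(triisopropylsilyl)oxy]pent-1-yn-1-yl}trimethylsilane | C[Si](C)(C)C#CC(O[Si](C(C)C)(C(C)C)C(C)C)C[C@H](OC#CCl)c1ccc(OCOC)cc1 | intermediate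
18 | lithium alkynyl ether (lithioethynyl ether of 13) | C[Si](C)(C)C#CC(O[Si](C(C)C)(C(C)C)C(C)C)C[C@H](OC#C[Li])c1ccc(OCOC)cc1 | intermediate
19 | {(3RS,5S)-5-[4-(methoxymethoxy)phenyl]-5-[(5-methylhex-4-en-1-yn-1-yl)oxy]-3-[(triisopropylsilyl)oxy]pent-1-yn-1-yl}trimethylsilane | C[Si](C)(C)C#CC(O[Si](C(C)C)(C(C)C)C(C)C)C[C@H](OC#CCC=C(C)C)c1ccc(OCOC)cc1 | intermediate
20 | (3RS,5S)-5-[4-(methoxymethoxy)phenyl]-5-[(5-methylhex-4-en-1-yn-1-yl)oxy]pent-1-yn-3-ol | C#CC(O)C[C@H](OC#CCC=C(C)C)c1ccc(OCOC)cc1 | intermediate
21 | (5S)-5-[4-(methoxymethoxy)phenyl]-5-[(5-methylhex-4-en-1-yn-1-yl)oxy]pent-1-yn-3-one | C#CC(=O)C[C@H](OC#CCC=C(C)C)c1ccc(OCOC)cc1 | intermediate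
22 | (2S)-2-[4-(methoxymethoxy)phenyl]-6,8-bis(3-methylbut-2-en-1-yl)-7-[(triisopropylsilyl)oxy]chroman-4-one | CC(C)=CCc1cc2c(c(CC=C(C)C)c1O[Si](C(C)C)(C(C)C)C(C)C)O[C@H](c1ccc(OCOC)cc1)CC2=O | intermediate
23 | (2S)-2-(4-hydroxyphenyl)-6,8-bis(3-methylbut-2-en-1-yl)-7-[(triisopropylsilyl)oxy]chroman-4-one | CC(C)=CCc1cc2c(c(CC=C(C)C)c1O[Si](C(C)C)(C(C)C)C(C)C)O[C@H](c1ccc(O)cc1)CC2=O | intermediate
24 | (2S)-7-hydroxy-2-(4-hydroxyphenyl)-6,8-bis(3-methylbut-2-en-1-yl)chroman-4-one | CC(C)=CCc1cc2c(c(CC=C(C)C)c1O)O[C@H](c1ccc(O)cc1)CC2=O | target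

**Step count**
- Total step count: 13.
- Longest linear sequence: 11 (steps 3–13).

**Steps most likely to fail**

**1. Step 11.**
- Steric crowding round the silyloxy group may make the siloxyalkyne insert in the reverse orientation.
- The terminal ynone may cyclotrimerise with itself.
- The ynone may combine with the siloxyalkyne in a Lewis-acid-type (2+2) addition.
- The diyne may fragment faster than it is consumed.

The fallback uses only known reaction types, sets out from 1 and rejoins the route at 22.
- Commercial 2,4-dihydroxyacetophenone is C-prenylated twice with 1 (KOH, aqueous MeOH) to give 3,5-diprenyl-2,4-dihydroxyacetophenone F1.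
- The non-chelated 4-OH is silylated (TIPSOTf, 2,6-lutidine) to give the 4-O-triisopropylsilyl ketone F2.
- Condensation with DMF dimethyl acetal gives the enaminone F3.
- Mild acid closes F3, with loss of dimethylamine, to 6,8-diprenyl-7-(triisopropylsilyloxy)chromone F4.
- An enantioselective conjugate addition of commercial 4-(methoxymethoxy)phenylboronic acid to F4 gives 22. The catalyst is Pd(OCOCF3)2 with t-BuPyOx, NH4PF6 and H2O in ClCH2CH2Cl, using the ligand antipode that gives the 2S product.

**2. Step 10.** The alkynyloxy group may be lost by enolisation–elimination or by retro-ene fragmentation during oxidation or concentration, because the new ketone acidifies the C3 hydrogens next to a very good leaving group.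

The fallback moves the oxidation behind the ring construction, sets out from 20 and rejoins at 22.
- Carbinol 20 is submitted with 6 to the conditions of step 11 to give the (2S)-flavan-4-ol F5 as a mixture of C4 epimers.
- The benzylic alcohol of F5 is then oxidised with MnO2 in CH2Cl2 to 22.
- No β-alkynyloxy ketone is ever present. The cost is that the C5–C6 bond loses its polarity match, so orientation rests on the C7–C8 pairing alone.

**3. Step 8.**
- Alkylation of the lithium alkynyl ether may be sluggish or go SN2′.
- Lithiation may compete at the benzylic position or ortho to the acetal.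
- The benzylic alkynyl ether may rearrange sigmatropically if warming is needed.

The fallback replaces the SN2 alkylation by a neutral cross-coupling, sets out from 16 and rejoins at 19.
- 18 is generated as before and trapped at −78 °C with Bu3SnCl to give the tributylstannyl alkynyl ether F6.
- F6 is joined to 1 by Stille coupling (Pd2(dba)3, AsPh3, THF, rt). The π-prenyl complex of divalent palladium should couple at its unsubstituted terminus.

**Further compounds**
F1 | step 11 | 1-[2,4-dihydroxy-3,5-bis(3-methylbut-2-en-1-yl)phenyl]ethan-1-one | CC(=O)c1cc(CC=C(C)C)c(O)c(CC=C(C)C)c1O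
F2 | step 11 | 1-{2-hydroxy-3,5-bis(3-methylbut-2-en-1-yl)-4-[(triisopropylsilyl)oxy]phenyl}ethan-1-one | CC(=O)c1cc(CC=C(C)C)c(O[Si](C(C)C)(C(C)C)C(C)C)c(CC=C(C)C)c1O
F3 | step 11 | (E)-3-(dimethylamino)-1-{2-hydroxy-3,5-bis(3-methylbut-2-en-1-yl)-4-[(triisopropylsilyl)oxy]phenyl}prop-2-en-1-one | CN(C)/C=C/C(=O)c1cc(CC=C(C)C)c(O[Si](C(C)C)(C(C)C)C(C)C)c(CC=C(C)C)c1O
F4 | step 11 | 6,8-bis(3-methylbut-2-en-1-yl)-7-[(triisopropylsilyl)oxy]-4H-chromen-4-one | O=c1ccoc2c(CC=C(C)C)c(O[Si](C(C)C)(C(C)C)C(C)C)c(CC=C(C)C)cc12
F5 | step 10 | (2S,4RS)-2-[4-(methoxymethoxy)phenyl]-6,8-bis(3-methylbut-2-en-1-yl)-7-[(triisopropylsilyl)oxy]chroman-4-ol | CC(C)=CCc1cc2c(c(CC=C(C)C)c1O[Si](C(C)C)(C(C)C)C(C)C)O[C@H](c1ccc(OCOC)cc1)CC2O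
F6 | step 8 | {(3RS,5S)-5-[4-(methoxymethoxy)phenyl]-5-{[(tributylstannyl)ethynyl]oxy}-3-[(triisopropylsilyl)oxy]pent-1-yn-1-yl}trimethylsilane | C[Si](C)(C)C#CC(O[Si](C(C)C)(C(C)C)C(C)C)C[C@H](OC#C[Sn](CCCC)(CCCC)CCCC)c1ccc(OCOC)cc1
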